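Time first: from 2.6 h to 3.2 h the theta flask gains 0.00260 M of X, against a scatter of 0.002 M in each reading.

| flask | J | L | Q | X | time |
|---|---|---|---|---|---|
| theta | 0.400 M | 0.480 M | 0.0200 M |  |  |
| alpha | 0.160 M | 0.240 M | 0.0200 M |  |  |
| delta | 0.400 M | 0.480 M | 0.0200 M | 0.120 M |  |
| eta | 0.400 M | 0.960 M | 0.0200 M |  |  |
| zeta | 0.160 M | 0.480 M | 0.0200 M |  | 3.2 h |

- theta run (time / h: [X] / M): 0.11: 0.0452; 0.35: 0.1099; 0.67: 0.1554; 1.1: 0.1922; 1.5: 0.2093; 2.0: 0.2205; 2.6: 0.2298; 3.2: 0.2324
- alpha run (time / h: [X] / M): 0.11: 0.0151; 0.35: 0.0434; 0.67: 0.0702; 1.1: 0.0878; 1.5: 0.0954; 2.0: 0.1035; 2.6: 0.1091; 3.2: 0.1107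
- delta run (time / h: [X] / M): 0.11: 0.1655; 0.35: 0.2274; 0.67: 0.2797; 1.1: 0.3129; 1.5: 0.3314; 2.0: 0.3400; 2.6: 0.3491; 3.2: 0.3507
- eta run (time / h: [X] / M): 0.11: 0.0473; 0.35: 0.1146; 0.67: 0.1634; 1.1: 0.2022; 1.5: 0.2130; 2.0: 0.2242; 2.6: 0.2315; 3.2: 0.2343

(each reading ± 0.002 M)

* reaction order in [L] at the outset, round the charge of the theta run, defined at two percent of the J turned into X
* reaction order in [J] at the outset, round the charge of the theta run, defined at two percent of the J turned into X (one fixed amount of X, the same in the runs compared)
* X in the zeta run at 3.2 h, as a share of the J charged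

- Overall: J + L -> X, with Q as catalyst.
- Constant volume, constant temperature.
- The analysis sees a species whether free or bound.
- "The second partner" is L.
- An order is taken over about fifteen percent of the charge, up and down.

Here is the oddity. At 3.2 h the theta flask stands at 58.1% of its J, the limiting reagent by charge, and twice the L in the eta flask gives 58.6%. Yet the alpha flask, with less J and half of theta's L, reaches a larger share, 69.2%.

Shares of different charges need a common measure. For theta we take 0.870: this is the reach, the natural log of one over the fraction of the J charged that is not found as X at 3.2 h. For a loss first order in J with a constant rate constant, it equals that constant times time, whatever the charge. Eta reads 0.881 and alpha 1.18. So doubling L multiplies the reach by 1.01, a step of 0.0110 against a scatter of 0.0119 in either reading. The gap between alpha and theta reads 0.310, wider than that step. We read this gap as going with the J charge, but that is our reading, since alpha differs from theta in J and in L together.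

Zeta has alpha's J and twice alpha's L, the same ratio as from theta to eta, and we assume the same factor at that lower J and lower L. Our reckoning gives a reach of 1.19, hence a share of 69.7%, give or take 1.23% of the charge from the scatter of alpha's last reading.

The forecast argues that "The plateaus fall well short of J or L exhaustion, so the catalyst is dying". It gives 0.1 for the order in L, 0.98 for the order in J, and 71.5% for zeta, a reach of 1.26, higher than ours.

The simulation gives 0.15 in L, 0.89 in J and 70.3% for zeta, so the forecast's order in L is too low and its other two values stand within their margins.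

    Q + J → QJ (66.96 M⁻¹ h⁻¹)
    QJ + L → X + Q (428.4 M⁻¹ h⁻¹)
    2 J → Qe (1.368 M⁻¹ h⁻¹)
    Q → Ju (0.6876 h⁻¹)

The zeta share is a reach of 1.21, against our 1.19. It is held down by two steps acting together, the passing of Q into Ju, the main one, and the passing of 2 J into Qe. The zeta run with Q into Ju taken away gives 85.0%, a reach of 1.90. With 2 J into Qe taken away it gives 82.1%, a reach of 1.72.

(The readings come from a simulation for substances that don't exist, and the scatter is random.)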